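The readings are simulated with made-up constants; noise was put on by code.

the same everywhere: gas phase 27 mM (held)
- dawn: substrate 0.15 M; run made earlier
- noon: substrate 0.60 M; run made earlier
- flask: substrate 0.30 M; time 5.0 d

| run | time / d | target / % | substrate / % |
|---|---|---|---|
| dawn | 0.250 | 0 | 100 |
| dawn | 0.833 | 5 | 90 |
| dawn | 1.25 | 5 | 82 |
| dawn | 2.00 | 17 | 70 |
| dawn | 3.00 | 23 | 63 |
| noon | 0.625 | 4 | 97 |
| noon | 1.25 | 6 | 88 |
| noon | 1.67 | 9 | 84 |
| noon | 2.50 | 9 | 75 |
| noon | 3.00 | 7 | 69 |

(readings scatter by 2 percentage points)

- the target standing at 5.0 d, as a percentage of the substrate charged
- concentration of dissolved gas in solution at 5.0 d, in percent of saturation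

- percentages count the substrate that a species holds: one side product B counts as two
- at the start none of the gas is dissolved
- the numbers in the tables scatter with a standard deviation of 2 percentage points
- steps thought possible: substrate + target -> side product B; gas phase <-> dissolved gas; 2 dissolved gas -> self-condensation product; substrate + dissolved gas -> target; substrate -> side product A

1. I began with amounts. One capture of dissolved gas makes one target, and each step to side product B spends one target and one more substrate. So, leaving side product A aside, capture in fractions of the charge is the mean of substrate lost and target standing.

2. Between 1.25 d and 3.00 d this gave 15.9 mM d⁻¹ in the dawn run, at 0.109 M of substrate on average. The noon run gave 34.3 mM d⁻¹ at 0.471 M. Substrate stood higher in the noon run by a larger factor than capture.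

3. I therefore set uptake equal to capture (a quasi-steady state), leaving self-condensation aside: uptake is U(1−s), and capture goes with substrate times s, where s is the fraction of saturation. The two runs gave U = 52.7 mM d⁻¹ and a substrate level of 0.252 M at which s is 0.5. Divided by a flask's charge, this level is the parity fraction f, and s = f/(f + a), with a the fraction of substrate left. For this flask f is 0.841.

4. But the gas starts undissolved. The balance sets in within about 0.234 d, which is far shorter than 5.0 d, so the objection fell.

5. But the noon capture, 10 percentage points, carries about 2 points of scatter, so f stayed rough.

6. The runs held 63 % and 69 % at 3.00 d. Taking their mean and the same fall per day, I put a at 50.0 % for the flask, so my own s was 62.7 %. For the target I committed to no number.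

7. The forecast gave 18 % and 55 %, holding that “gas supply limits the reaction”.

8. The flask gave 22.9 % and 65.0 %.

    substrate + target → side product B (k = 0.0460 M⁻¹ h⁻¹)
    gas phase ⇌ dissolved gas, rate k2*(csat - [dissolved gas]) (kL = 0.0950 h⁻¹)
    2 dissolved gas → self-condensation product (k = 0.270 M⁻¹ h⁻¹)
    substrate + dissolved gas → target (k = 0.310 M⁻¹ h⁻¹)
    substrate → side product A (k = 8.00 × 10⁻⁴ h⁻¹)

With the flask's 42 % of substrate left at 5.0 d, the parity fraction gives 66.5 % of saturation against the 65.0 % found. The target in this flask stands at 22.9 % through the pace of uptake, acting together with the path to side product B: each is a part of the cause, and taking away the first gives 35.8 %, the second 39.0 %. In the neighbour flask with 0.51 M of substrate, 46 % was left, so its own f gives 51.8 % of saturation, and its dissolved gas stood at 52.9 %.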